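J is what you read, and each J made has cost one E and one Q, so every reading also tells you what is left of E, the limiting reagent, and of Q, bound and free counted together.

| flask | E | Q | X | time |
|---|---|---|---|---|
| east | 0.800 M | 0.960 M | 0.0240 M |  |
| south | 0.400 M | 0.960 M | 0.0240 M |  |
| south-east | 0.400 M | 0.560 M | 0.0240 M | 83 min |

| run | time / min | [J] / M |
|---|---|---|
| east run | 3.3 | 0.104 |
| east run | 7.4 | 0.195 |
| east run | 17 | 0.350 |
| east run | 37 | 0.529 |
| east run | 83 | 0.673 |
| south run | 3.3 | 0.047 |
| south run | 7.4 | 0.095 |
| south run | 17 | 0.188 |
| south run | 37 | 0.293 |
| south run | 83 | 0.375 |

(each reading ± 0.004 M)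

1. reaction order in [E] at the outset, round the charge of the east run, defined at two percent of the E turned into J (one fixed amount of J, the same in the runs compared)
2. J in the south-east run at 83 min, as a share of the E charged

- Overall: E + Q -> J, with X as catalyst.
- Constant volume, constant temperature.
- Bound and free are read together.
- An order is taken over about fifteen percent of the charge, up and down.

The last east reading, 0.673 M of J at 83 min, leaves 0.127 M of E and 0.287 M of Q. Divide the ratio of Q to E left by the same ratio in the charge and take the logarithm: this gives the excess clock Θ 0.633. If the rate is first order in each of E and Q, with constant k, then Θ equals k times the excess of Q over E times the time.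

The south-east flask has the east run's excess, 0.160 M, and is asked at the same time, so I carry Θ over unchanged. With its own charge ratio, that leaves 0.0978 M of E, so my reckoning gives 75.6 % of the E as J.

Is one number enough? Scaled to the south run's excess, Θ becomes 2.22, which predicts 0.373 M of J at 83 min. The south run reads 0.375 M, within the scatter of 0.004 M.

The forecast gives 76 %, between 73 % and 79 %, and an order in E of 1.1, between 0.93 and 1.3. Of the south run's constant it says that it “starts a little low and drifts up”.

The flask gives 78.2 % and an order in E of 1.0.

    X + E + Q → J + X (2.106 /M²/min)
    E + Q → J (0.01722 /M/min)
    2 Q ⇌ Q2, settled at all times (0.5090 /M)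

Folded back, 78.2 % makes Θ in the south-east flask 0.706, higher than the east run's 0.633 at the same excess and time, but that east value rests on one reading, and one standard deviation of it moves Θ by 0.0176. With the tying up of Q as Q2 taken away, the south-east run gives 83.6 % of J in place of 78.2 %. With that same step taken away, the apparent order in Q is 1.0 in place of 0.74.

All runs stem from a simulated flask on assumed constants; noise was put on by code.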